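The numbers in the tables were generated by integration with made-up constants.

Getting more target out than substrate went in was impossible, so I asked how near each vessel would come to that ceiling of 100 percent.

| setting | south-west | north-west | blue | red | ochre | grey |
|---|---|---|---|---|---|---|
| substrate | 1.5 M | 2.1 M | 1.5 M | 1.5 M | 1.5 M | 1.5 M |
| remark | run made earlier | run made earlier | everything together in a closed stirred flask, run for 4.0 min | one stirred flow tank at steady state, fed with the mixture as stated, mean residence time 12.0 min | plug flow through a tube for 4.0 min, no back-mixing | one stirred flow tank at steady state, fed with the mixture as stated, mean residence time 4.0 min |
| time |  |  | 4.0 min |  | 4.0 min |  |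

| run | time / min | target / % | substrate / % |
|---|---|---|---|
| south-west | 0.500 | 98 | 0 |
| south-west | 1.00 | 99 | 0 |
| south-west | 1.50 | 98 | 0 |
| south-west | 2.50 | 99 | 0 |
| south-west | 3.00 | 95 | 0 |
| south-west | 4.00 | 99 | 0 |
| north-west | 0.200 | 30 | 72 |
| north-west | 0.667 | 98 | 3 |
| north-west | 1.00 | 96 | 0 |
| north-west | 1.50 | 97 | 0 |
| north-west | 2.50 | 98 | 3 |
| north-west | 3.00 | 97 | 0 |
| north-west | 4.00 | 97 | 4 |

(each reading ± 1.5 percentage points)

1. the set-up with the highest amount of target at the outlet or at the end, in percent of the substrate put in ("none" if the first two lie within 2 percentage points) (blue / red / ochre / grey / none)
2. amount of target at the outlet or at the end, in percent of the substrate put in, blue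
3. amount of target at the outlet or at the end, in percent of the substrate put in, red
4. amount of target at the outlet or at the end, in percent of the substrate put in, ochre
5. amount of target at the outlet or at the end, in percent of the substrate put in, grey

- the stated concentrations are those of everything mixed, before any reaction; amounts are the same in each set-up
- the analysis behind the earlier runs scatters by 1.5 percentage points, standard deviation
- the earlier runs were made in a closed, stirred flask

I took the settings in turn. The charge came first: by hand, a richer charge might have shifted the yield. But the north-west run, at 2.1 M, read 98% target at 0.667 min, which is inside the band of the south-west run, between 95% and 99%.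

Time came next: by hand, I expected more time to give more target in this flask while substrate remained. The south-west run already read 0% substrate at 0.500 min, and target stayed flat afterwards. So I compared each vessel's time t with the finishing time t_f, the earliest reading with substrate gone:

M = t / t_f = 8.00 for blue

M is the time margin, the time a vessel gives over the time the closed flask was read to need at that charge. The reading t_f is an upper bound on the finishing time, and M is a lower bound on the margin.

At the small end of M, target is low: 30% at 0.200 min in the north-west run. At the large end it sits on the plateau. Joining the ends, target climbs until M reaches about 1, then stays flat.

The vessel came last. A tube without back-mixing repeats the closed flask's history, so ochre has blue's M. Grey's residence time equals blue's time, so it has that M too, while red has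

M = 24.0

which is a longer margin than grey's. A tank works at its outlet concentration, though, so M reads less surely there.

The forecast gave none as best, with blue 98%, red 97.5%, ochre 98% and grey 96.5%. For the tanks it said: “the low-concentration tail is unmeasured, so they may lose a point or two, grey most”.

The simulation gave none, with blue 97.7%, red 97.4%, ochre 97.7% and grey 96.9%.

    substrate + target → side product (k = 0.00400 L mol⁻¹ s⁻¹)
    substrate + target → 2 target (k = 0.340 L mol⁻¹ s⁻¹)
    substrate → target (k = 6.20 × 10⁻⁵ s⁻¹)

In blue at 0.298 min, the step in which substrate and target give two target used substrate 85 times faster than the step to side product, a ratio usually called the selectivity factor. By 2.00 min blue held 0% substrate, 97.7% target and 2.32% side product, each unit of which counts as two of the charge. Blue, with M = 8.00, stood on the plateau, and ten times the time changed nothing. Blue read at 10 min has M = 20.0 and holds 97.7% target.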